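**Known runs.** At early times L climbs from nothing, so a slope reads directly as the share of the Q charged that appears as L per minute.

| flask | Q | X | remark | time | volume of the second phase over the first |
|---|---|---|---|---|---|
| south | 10 mM | 6.5 mM | run made earlier |  |  |
| south-west | 10 mM | 26 mM | run made earlier |  |  |
| north-east | 20 mM | 13 mM | run made earlier |  |  |
| flask | 10 mM | 13.0 mM |  | 12 min | 1.0 |

- south (time / min: L / %): 1.00: 1.6; 1.50: 5.2; 3.00: 4.0; 5.00: 6.4; 8.00: 2.7; 15.0: 3.8
- south-west (time / min: L / %): 1.00: 7.7; 1.50: 10.6; 3.00: 14.2; 5.00: 13.3; 8.00: 8.7; 15.0: 5.3
- north-east (time / min: L / %): 1.00: 3.1; 2.00: 5.0; 4.00: 7.3; 8.00: 7.0; 15.0: 5.2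

(standard deviation of a reading: 1 percentage point)

- charges count per volume of the first phase; a concentration in a rate is the amount of a species over the volume of its own phase; every rate counts per litre of the first phase
- the earlier runs hold the two phases in the same ratio of volumes as the flask asked about
- a reading or a percentage of L counts all its forms, free or not

* the best time, 12 min at the latest, for L
* the amount of L, in percent of the Q charged, at that time
* the first time at which L reaches 5.2%, in the same percent, in min

**Early end.** Let a be the first two readings summed over their two times summed. At the flask's Q charge, the south run gives 0.0272 min⁻¹ and the south-west run 0.0732 min⁻¹. The flask's X lies at their geometric mean, so the same mean of the slopes is taken as κ, the early net share of the Q charged that appears as L per minute in the flask, 0.0446 min⁻¹, an initial rate.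

**First doubt.** The north-east run has the flask's X, so it might serve directly. But its a is 0.0270 min⁻¹, lower than κ, at twice the flask's Q. The percentages therefore do not carry across a change of Q, and κ stands. It puts 5.2% in the flask at 1.17 min.

**Late end.** In the south-west run L falls from the fifth reading to the sixth at 0.0708 min⁻¹, close to its a. A guess suggests itself: past the peak, L might fall at κ.

**Second doubt.** That match rests on one pair of readings, each with a scatter of 1 percentage point, and the north-east run falls at 0.0425 min⁻¹ against its a of 0.0270 min⁻¹. The guess is dropped, and the peak is taken from the highest readings instead.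

**The join.** The highest readings of the south and south-west runs give a geometric mean of 9.53%, itself uncertain by the scatter. Scaling the south-west peak time by its a over κ puts the flask's peak near 4.92 min.

**Result.** The forecast, later on both times, gives 5.6 min, 7.6% and 1.85 min, holding that “The north-east run has the same X as the flask, so I expect nearly the same percentages”. The flask gives 4.04 min, 10.3% and 1.20 min.

    D + L → J (k = 1.30 M⁻¹ s⁻¹)
    Q + D → L (k = 0.830 M⁻¹ s⁻¹)
    L ⇌ E, rate k3*([L] - [E]/K3) per volume of the first phase (partition coefficient = 0.660, kL = 0.0120 s⁻¹)
    L ⇌ Z (K = 30.0, k = 0.0150 s⁻¹)
    D ⇌ X, rate k5*([D] - [X]/K5) per volume of the first phase (partition coefficient = 2.60, kL = 0.0130 s⁻¹)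
    L → G (k = 0.00170 s⁻¹)

**Fall.** In the flask at 2.54 min, reaction-phase L turns into Z with a half-life of 0.77 min by the forward step alone, far shorter than the 10 min that Q has by Q + D at 12.0 min. That Q rate is 0.0685 min⁻¹, and L falls from its best to 12 min at 0.0618 min⁻¹. κ times 1.20 min gives 5.35%, and the flask then holds 5.18%. κ times 8.0 min gives 35.7%, and the flask left until then holds 8.33%.

All runs are simulated from invented constants, noise included.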